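**Retrosynthetic overview**

- The bromohydrin is unveiled last by invertive bromide opening (at C10) of a (10S,11S)-epoxy macrolactone. The 15-membered lactone comes from a palladium-catalysed carbonylative macrolactonisation (aryl bromide + CO + C14–OH).
- The aryl–CH2–ring bond comes from a Suzuki–Miyaura coupling of a cyclohexa-1,4-dienyl pinacol boronate with a benzylic bromide made from o-cresol.
- The cyclohexa-1,4-diene and its C7 stereocentre come from an enantioselective cobalt-catalysed [4+2] of an (E)-1,3-diene with 1-propynyl pinacol boronate (the new step).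
- The diene comes from SO2 extrusion of a 3-sulfolene. C9–C10 comes from a Negishi coupling of a sulfolenyl-ethylzinc with an (E)-vinyl iodide (carboalumination). The epoxide is set by Shi epoxidation and C14 by CBS reduction.
- Ring order: oxirane, then cyclohexadiene, then 15-membered lactone.

Assumption: working numbering is C1 = benzylic CH2; ring C2 (bears C1), C3 (Me), C4 (CH2), C5 (=CH), C6 (Me), C7 (CH); chain C8, C9, C10 (Br), C11 (OH, Me), C12, C13, C14 (O-acyl), C15 (=C16H2, Me); the target is (7S,10R,11S,14S).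

Assumption: in step 14 whichever antipode of the bisphosphine delivers 23 (7S in the target) is taken; both are equally available, and the first run shows the sense of induction.

**Step 1**
Reactants: 1 pent-4-ynoic acid
Product: 3 N-methoxy-N-methylpent-4-ynamide, via acyl imidazolide 2 (not isolated)
Conditions: CDI, CH2Cl2, rt, 1 h; then MeNH(OMe)·HCl, rt
Reagents that add atoms: 1,1'-carbonyldiimidazole (O=C(n1ccnc1)n1ccnc1, atoms kept only in 2); N,O-dimethylhydroxylamine hydrochloride (CNOC.Cl)
Why: Acyl-imidazolide activation followed by amidation is a standard Weinreb amide synthesis and leaves the terminal alkyne untouched.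

**Step 2**
Reactants: 3 N-methoxy-N-methylpent-4-ynamide; 4 isopropenylmagnesium bromide (CH2=C(CH3)MgBr)
Product: 5 2-methylhept-1-en-6-yn-3-one
Conditions: 4 (2.3 eq), THF, −78 → 0 °C; inverse quench into cold 1 M HCl
Reagents that add atoms: none
Why: Grignard addition to a Weinreb amide stops at the chelated tetrahedral intermediate, so the isopropenyl ketone is released only on acidic quench; one equivalent of 4 is spent on the alkyne C–H, which is reprotonated.

**Step 3**
Reactants: 5 2-methylhept-1-en-6-yn-3-one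
Product: 6 (3S)-2-methylhept-1-en-6-yn-3-ol
Conditions: (R)-2-methyl-CBS-oxazaborolidine (15 mol%), catecholborane, PhMe, −78 °C
Reagents that add atoms: none
Why: Corey–Bakshi–Shibata reduction with the isopropenyl group as the large substituent delivers hydride to one carbonyl face and sets C14 as S; catecholborane at −78 °C does not hydroborate the alkyne.

**Step 4**
Reactants: 6 (3S)-2-methylhept-1-en-6-yn-3-ol
Product: 7 tert-butyl(dimethyl){[(3S)-2-methylhept-1-en-6-yn-3-yl]oxy}silane
Conditions: t-BuMe2SiCl, imidazole, DMF, rt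
Reagents that add atoms: tert-butyldimethylsilyl chloride (CC(C)(C)[Si](C)(C)Cl)
Why: Standard silylation; the silyl ether keeps O14 from opening the later epoxide to a tetrahydrofuran.

**Step 5**
Reactants: 7 tert-butyl(dimethyl){[(3S)-2-methylhept-1-en-6-yn-3-yl]oxy}silane
Product: 9 tert-butyl{[(3S,6E)-7-iodo-2,6-dimethylhepta-1,6-dien-3-yl]oxy}dimethylsilane, via alkenyl(dimethyl)alane 8 (not isolated)
Conditions: Me3Al (3 eq), Cp2ZrCl2 (0.25 eq), CH2Cl2, 0 °C → rt; then I2, THF, −30 → 0 °C
Reagents that add atoms: trimethylaluminium (C[Al](C)C); iodine (II)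
Why: Zirconium-catalysed syn-carboalumination (Negishi) puts methyl on the internal and aluminium on the terminal alkyne carbon, and iodinolysis with retention gives the (E)-vinyl iodide that fixes the C10=C11 geometry.

**Step 6**
Reactants: 10 2-iodoethanol
Product: 11 tert-butyl(2-iodoethoxy)dimethylsilane
Conditions: t-BuMe2SiCl, imidazole, CH2Cl2, 0 °C → rt
Reagents that add atoms: tert-butyldimethylsilyl chloride (CC(C)(C)[Si](C)(C)Cl)
Why: Routine silylation of a primary alcohol gives a two-carbon electrophile without a free OH.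

**Step 7**
Reactants: 12 3-methyl-2,5-dihydrothiophene 1,1-dioxide (3-methyl-3-sulfolene); 11 tert-butyl(2-iodoethoxy)dimethylsilane
Product: 13 2-(2-{[tert-butyl(dimethyl)silyl]oxy}ethyl)-3-methyl-2,5-dihydrothiophene 1,1-dioxide (racemic)
Conditions: LiN(SiMe3)2 added to 12 + 11 in THF/HMPA, −78 °C
Reagents that add atoms: none
Why: Deprotonation with in-situ alkylation of 3-methyl-3-sulfolene occurs at C2 (allyl anion with the methyl on its central carbon), the known sulfolene route to (E)-3-methyl-1,3-dienes; the racemic centre is erased in step 12.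

**Step 8**
Reactants: 13 silyl ether of the alkylated sulfolene
Product: 14 2-(2-hydroxyethyl)-3-methyl-2,5-dihydrothiophene 1,1-dioxide (racemic)
Conditions: AcCl (cat.), MeOH, 0 °C → rt
Reagents that add atoms: none
Why: Acid-catalysed methanolysis removes the primary silyl ether, and acid avoids the base-induced isomerisation of the 3-sulfolene to the conjugated 2-sulfolene.

**Step 9**
Reactants: 14 2-(2-hydroxyethyl)-3-methyl-2,5-dihydrothiophene 1,1-dioxide
Product: 15 2-(2-iodoethyl)-3-methyl-2,5-dihydrothiophene 1,1-dioxide (racemic)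
Conditions: I2, PPh3, imidazole, CH2Cl2, 0 °C
Reagents that add atoms: iodine (II)
Why: Appel-type iodination of a primary alcohol is reliable and the sulfolene is inert to it.

**Step 10**
Reactants: 15 2-(2-iodoethyl)-3-methyl-2,5-dihydrothiophene 1,1-dioxide; 9 (E)-vinyl iodide
Product: 17 2-[(3E,7S)-7-{[tert-butyl(dimethyl)silyl]oxy}-4,8-dimethylnona-3,8-dien-1-yl]-3-methyl-2,5-dihydrothiophene 1,1-dioxide (1:1 epimers at the sulfolene carbon), via alkylzinc iodide 16 (not isolated)
Conditions: Zn dust (BrCH2CH2Br/Me3SiCl activated), THF, 40 °C; then 9, Pd(PPh3)4 (4 mol%), THF, rt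
Reagents that add atoms: zinc ([Zn], kept only in 16)
Why: Zinc insertion into the primary iodide and Negishi sp3–sp2 coupling with zerovalent palladium form the C9–C10 bond with retention of the (E)-geometry; sulfone and silyl ether are inert to the organozinc.

**Step 11**
Reactants: 17 Negishi product
Product: 18 2-(2-{(2S,3S)-3-[(3S)-3-{[tert-butyl(dimethyl)silyl]oxy}-4-methylpent-4-en-1-yl]-3-methyloxiran-2-yl}ethyl)-3-methyl-2,5-dihydrothiophene 1,1-dioxide
Conditions: ent-Shi ketone (L-fructose-derived, 0.3 eq), KHSO5 (as Oxone, 2KHSO5·KHSO4·K2SO4), K2CO3, Bu4NHSO4, MeCN/CH2(OMe)2/aq. Na2B4O7–Na2EDTA, pH 10.5, 0 °C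
Reagents that add atoms: potassium peroxymonosulfate ([K+].[O-]S(=O)(=O)OO)
Why: Shi asymmetric epoxidation: the chiral dioxirane attacks the electron-rich trisubstituted C10=C11 alkene under catalyst control to give the (10S,11S)-epoxide, while the 1,1-disubstituted allylic-ether alkene and the sulfone-deactivated ring alkene react far more slowly.

**Step 12**
Reactants: 18 epoxy sulfolene
Product: 19 (2S,3S)-2-[(3S)-3-{[tert-butyl(dimethyl)silyl]oxy}-4-methylpent-4-en-1-yl]-2-methyl-3-[(3E)-4-methylhexa-3,5-dien-1-yl]oxirane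
Conditions: PhMe, NaHCO3 (solid), 115 °C, Ar sweep, 2 h
Reagents that add atoms: none
Why: Thermal cheletropic extrusion of SO2 from a 2-alkyl-3-sulfolene is stereospecific (the substituent rotates outward) and gives only the (E)-diene; bicarbonate and the gas sweep remove SO2 before it can attack the epoxide.

**Step 13**
Reactants: 20 prop-1-yn-1-ylmagnesium bromide (CH3C≡CMgBr)
Product: 22 4,4,5,5-tetramethyl-2-(prop-1-yn-1-yl)-1,3,2-dioxaborolane, via borate complex 21 (not isolated)
Conditions: i-PrOBpin, THF, −78 °C → rt; then HCl in Et2O, −78 °C → rt; distil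
Reagents that add atoms: 2-isopropoxy-4,4,5,5-tetramethyl-1,3,2-dioxaborolane (CC(C)OB1OC(C)(C)C(C)(C)O1)
Why: Borylation of an alkynyl Grignard reagent with an alkoxyboronate and anhydrous acid release of the boronic ester is the standard route to alkynyl pinacol boronates.

**Step 14**
Reactants: 19 epoxy (E)-diene; 22 1-propynyl pinacol boronate
Product: 23 2-[(6R)-6-(2-{(2S,3S)-3-[(3S)-3-{[tert-butyl(dimethyl)silyl]oxy}-4-methylpent-4-en-1-yl]-3-methyloxiran-2-yl}ethyl)-2,5-dimethylcyclohexa-1,4-dien-1-yl]-4,4,5,5-tetramethyl-1,3,2-dioxaborolane (C7 is R by CIP only because boron lowers the rank of C2; same spatial arrangement as 7S in the target)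
Conditions: CoBr2(BDPP) (10 mol%, ligand antipode giving 23), Zn powder (20 mol%), Na[B(3,5-(CF3)2C6H3)4] (15 mol%), 22 (1.5 eq, slow addition), CH2Cl2, 0 °C → rt
Reagents that add atoms: none
Why: Proposed new method: an enantio- and regioselective [4+2] on cationic monovalent cobalt bearing a C2-symmetric bisphosphine, in which oxidative cyclisation of the cobalt-bound s-cis diene and the alkyne first joins the unsubstituted diene terminus C4 to the less hindered methyl-bearing alkyne carbon (boron stays alpha to cobalt), reductive elimination then joins the boron-bearing carbon to C7, and because both bonds form on the diene face held by cobalt the ligand's choice of that face sets C7; the closest known chemistry is the racemic CoBr2(dppe)/Zn/ZnI2 [4+2] of alkynyl pinacol boronates with 1,3-dienes together with enantioselective cationic cobalt–bisphosphine cycloadditions of dienes, and what is new is asymmetric induction at a bis-allylic ring carbon on a 1,2-disubstituted, epoxide-bearing diene.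

**Step 15**
Reactants: 23 cyclohexadienyl boronate silyl ether
Product: 24 the C14 alcohol of 23 (free secondary allylic OH; boronate and epoxide unchanged)
Conditions: Bu4NF/AcOH (1:1, 3 eq), THF, 0 °C → rt; chromatography on Et3N-washed silica
Reagents that add atoms: none
Why: Buffered fluoride desilylation frees the secondary alcohol before the fluoride-labile aryl silyl ether enters the molecule, and the acetic acid buffer keeps alkoxide, boronate and epoxide from reacting.

**Step 16**
Reactants: 25 2-methylphenol (o-cresol)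
Product: 26 4-bromo-2-methylphenol
Conditions: NBS (1.0 eq), MeCN, 0 °C → rt
Reagents that add atoms: N-bromosuccinimide (O=C1CCC(=O)N1Br)
Why: Electrophilic aromatic bromination goes para to the hydroxyl group, the position that later carries the carbonyl.

**Step 17**
Reactants: 26 4-bromo-2-methylphenol
Product: 27 (4-bromo-2-methylphenoxy)tri(propan-2-yl)silane
Conditions: i-Pr3SiCl, imidazole, DMF, rt
Reagents that add atoms: chlorotri(propan-2-yl)silane (CC(C)[Si](Cl)(C(C)C)C(C)C)
Why: Silylation gives an aryl ether bulky enough to survive aqueous base in the Suzuki step and the carbonylation.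

**Step 18**
Reactants: 27 (4-bromo-2-methylphenoxy)tri(propan-2-yl)silane
Product: 28 [4-bromo-2-(bromomethyl)phenoxy]tri(propan-2-yl)silane
Conditions: NBS (1.05 eq), AIBN (5 mol%), PhCF3, 85 °C
Reagents that add atoms: N-bromosuccinimide (O=C1CCC(=O)N1Br)
Why: Wohl–Ziegler radical bromination functionalises the only benzylic position.

**Step 19**
Reactants: 24 cyclohexadienyl boronate alcohol; 28 benzylic bromide
Product: 29 (3S)-5-[(2S,3S)-3-{2-[(1S)-2-{[5-bromo-2-(triisopropylsilyloxy)phenyl]methyl}-3,6-dimethylcyclohexa-2,5-dien-1-yl]ethyl}-2-methyloxiran-2-yl]-2-methylpent-1-en-3-ol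
Conditions: Pd(PPh3)4 (5 mol%), K3PO4 (3 eq), THF/H2O (10:1), 50 °C
Reagents that add atoms: none
Why: Suzuki–Miyaura sp2–sp3 coupling: zerovalent palladium inserts into the benzylic C–Br bond far faster than into the electron-rich aryl C–Br bond, so the alkenyl boronate is benzylated, the aryl bromide is kept and the basic medium leaves the hydroxy epoxide intact.

**Step 20**
Reactants: 29 seco aryl bromide alcohol
Product: 30 (7S,10S,11S,14S)-10,11-epoxy macrolactone as its aryl triisopropylsilyl ether (target skeleton with the oxirane in place of the bromohydrin)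
Conditions: Pd(OAc)2 (10 mol%), Xantphos (12 mol%), CO (1 atm), Et3N (3 eq), DMAP (0.5 eq), PhMe, 85 °C, syringe-pump addition to 2 mM
Reagents that add atoms: carbon monoxide ([C-]#[O+])
Why: Palladium-catalysed carbonylative macrolactonisation: oxidative addition into the aryl bromide, CO insertion and intramolecular capture of the acylpalladium by the C14 hydroxyl (DMAP relay, high dilution) form the aryl–C(=O) bond and the 15-membered ring in one coupling with retention at C14.

**Step 21**
Reactants: 30 epoxy macrolactone silyl ether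
Product: 31 (7S,10S,11S,14S)-10,11-epoxy macrolactone with free phenol
Conditions: Bu4NF/AcOH (1:1, 1.2 eq), THF, 0 °C, 15 min
Reagents that add atoms: none
Why: Aryl silyl ethers are cleaved by buffered fluoride within minutes, and doing this before the bromide step means the bromohydrin never meets a basic fluoride source.

**Step 22**
Reactants: 31 epoxy macrolactone phenol
Product: 32 target, (7S,10R,11S,14S)-bromohydrin macrolactone (CNP0186361.2)
Conditions: Li2NiBr4 (0.4 M in THF, 3 eq), THF, 0 °C → rt; pH 7 phosphate buffer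
Reagents that add atoms: dilithium tetrabromonickelate ([Li+].[Li+].Br[Ni-2](Br)(Br)Br)
Why: Li2NiBr4 delivers soft bromide in an SN2 opening at the less substituted C10 with inversion (10S to 10R) while the C11–O bond is untouched (11S tertiary alcohol), which gives exactly the anti bromohydrin of the target.

**Compound list**

1 | pent-4-ynoic acid | C#CCCC(=O)O | starting material
2 | 1-(1H-imidazol-1-yl)pent-4-yn-1-one | C#CCCC(=O)n1ccnc1 | intermediate
3 | N-methoxy-N-methylpent-4-ynamide | C#CCCC(=O)N(C)OC | intermediate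
4 | isopropenylmagnesium bromide | C=C(C)[Mg]Br | starting material
5 | 2-methylhept-1-en-6-yn-3-one | C=C(C)C(=O)CCC#C | intermediate
6 | (3S)-2-methylhept-1-en-6-yn-3-ol | C=C(C)[C@@H](O)CCC#C | intermediate
7 | tert-butyl(dimethyl){[(3S)-2-methylhept-1-en-6-yn-3-yl]oxy}silane | C=C(C)[C@@H](O[Si](C)(C)C(C)(C)C)CCC#C | intermediate
8 | [(1E,5S)-5-{[tert-butyl(dimethyl)silyl]oxy}-2,6-dimethylhepta-1,6-dien-1-yl]dimethylalane | C=C(C)[C@@H](O[Si](C)(C)C(C)(C)C)CC/C(C)=C/[Al](C)C | intermediate
9 | tert-butyl{[(3S,6E)-7-iodo-2,6-dimethylhepta-1,6-dien-3-yl]oxy}dimethylsilane | C=C(C)[C@@H](O[Si](C)(C)C(C)(C)C)CC/C(C)=C/I | intermediate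
10 | 2-iodoethanol | OCCI | starting material
11 | tert-butyl(2-iodoethoxy)dimethylsilane | CC(C)(C)[Si](C)(C)OCCI | intermediate
12 | 3-methyl-2,5-dihydrothiophene 1,1-dioxide | CC1=CCS(=O)(=O)C1 | starting material
13 | 2-(2-{[tert-butyl(dimethyl)silyl]oxy}ethyl)-3-methyl-2,5-dihydrothiophene 1,1-dioxide, racemic | CC1=CCS(=O)(=O)C1CCO[Si](C)(C)C(C)(C)C | intermediate
14 | 2-(2-hydroxyethyl)-3-methyl-2,5-dihydrothiophene 1,1-dioxide, racemic | CC1=CCS(=O)(=O)C1CCO | intermediate
15 | 2-(2-iodoethyl)-3-methyl-2,5-dihydrothiophene 1,1-dioxide, racemic | CC1=CCS(=O)(=O)C1CCI | intermediate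
16 | [2-(3-methyl-1,1-dioxido-2,5-dihydrothiophen-2-yl)ethyl]zinc iodide | CC1=CCS(=O)(=O)C1CC[Zn]I | intermediate
17 | 2-[(3E,7S)-7-{[tert-butyl(dimethyl)silyl]oxy}-4,8-dimethylnona-3,8-dien-1-yl]-3-methyl-2,5-dihydrothiophene 1,1-dioxide, 1:1 epimers at the sulfolene carbon | C=C(C)[C@@H](O[Si](C)(C)C(C)(C)C)CC/C(C)=C/CCC1C(C)=CCS1(=O)=O | intermediate
18 | 2-(2-{(2S,3S)-3-[(3S)-3-{[tert-butyl(dimethyl)silyl]oxy}-4-methylpent-4-en-1-yl]-3-methyloxiran-2-yl}ethyl)-3-methyl-2,5-dihydrothiophene 1,1-dioxide, 1:1 epimers at the sulfolene carbon | C=C(C)[C@@H](O[Si](C)(C)C(C)(C)C)CC[C@]1(C)O[C@H]1CCC2C(C)=CCS2(=O)=O | intermediate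
19 | (2S,3S)-2-[(3S)-3-{[tert-butyl(dimethyl)silyl]oxy}-4-methylpent-4-en-1-yl]-2-methyl-3-[(3E)-4-methylhexa-3,5-dien-1-yl]oxirane | C=C(C)[C@@H](O[Si](C)(C)C(C)(C)C)CC[C@]1(C)O[C@H]1CC/C=C(C)/C=C | intermediate
20 | prop-1-yn-1-ylmagnesium bromide | CC#C[Mg]Br | starting material
21 | bromomagnesium isopropoxy(pinacolato)(prop-1-yn-1-yl)borate | CC#C[B-]1(OC(C)C)OC(C)(C)C(C)(C)O1.[Mg+]Br | intermediate
22 | 4,4,5,5-tetramethyl-2-(prop-1-yn-1-yl)-1,3,2-dioxaborolane | CC#CB1OC(C)(C)C(C)(C)O1 | intermediate
23 | 2-[(6R)-6-(2-{(2S,3S)-3-[(3S)-3-{[tert-butyl(dimethyl)silyl]oxy}-4-methylpent-4-en-1-yl]-3-methyloxiran-2-yl}ethyl)-2,5-dimethylcyclohexa-1,4-dien-1-yl]-4,4,5,5-tetramethyl-1,3,2-dioxaborolane | C=C(C)[C@@H](O[Si](C)(C)C(C)(C)C)CC[C@]1(C)O[C@H]1CC[C@H]2C(C)=CCC(C)=C2B3OC(C)(C)C(C)(C)O3 | intermediate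
24 | (3S)-5-[(2S,3S)-3-{2-[(1R)-3,6-dimethyl-2-(4,4,5,5-tetramethyl-1,3,2-dioxaborolan-2-yl)cyclohexa-2,5-dien-1-yl]ethyl}-2-methyloxiran-2-yl]-2-methylpent-1-en-3-ol | C=C(C)[C@@H](O)CC[C@]1(C)O[C@H]1CC[C@H]2C(C)=CCC(C)=C2B3OC(C)(C)C(C)(C)O3 | intermediate
25 | 2-methylphenol | Cc1ccccc1O | starting material
26 | 4-bromo-2-methylphenol | Cc1cc(Br)ccc1O | intermediate
27 | (4-bromo-2-methylphenoxy)tri(propan-2-yl)silane | Cc1cc(Br)ccc1O[Si](C(C)C)(C(C)C)C(C)C | intermediate
28 | [4-bromo-2-(bromomethyl)phenoxy]tri(propan-2-yl)silane | BrCc1cc(Br)ccc1O[Si](C(C)C)(C(C)C)C(C)C | intermediate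
29 | (3S)-5-[(2S,3S)-3-{2-[(1S)-2-{[5-bromo-2-(triisopropylsilyloxy)phenyl]methyl}-3,6-dimethylcyclohexa-2,5-dien-1-yl]ethyl}-2-methyloxiran-2-yl]-2-methylpent-1-en-3-ol | C=C(C)[C@@H](O)CC[C@]1(C)O[C@H]1CC[C@H]2C(C)=CCC(C)=C2Cc3cc(Br)ccc3O[Si](C(C)C)(C(C)C)C(C)C | intermediate
30 | (7S,10S,11S,14S)-10,11-epoxy macrolactone, aryl triisopropylsilyl ether (target ring system with oxirane at C10–C11) | C=C(C)[C@@H]1CC[C@]2(C)O[C@H]2CC[C@H]3C(C)=CCC(C)=C3Cc4cc(ccc4O[Si](C(C)C)(C(C)C)C(C)C)C(=O)O1 | intermediate
31 | (7S,10S,11S,14S)-10,11-epoxy macrolactone, free phenol | C=C(C)[C@@H]1CC[C@]2(C)O[C@H]2CC[C@H]3C(C)=CCC(C)=C3Cc4cc(ccc4O)C(=O)O1 | intermediate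
32 | CNP0186361.2, (7S,10R,11S,14S)-10-bromo-11-hydroxy macrolactone | C=C(C)[C@@H]1CC[C@](C)(O)[C@H](Br)CC[C@H]2C(C)=CCC(C)=C2Cc2cc(ccc2O)C(=O)O1 | target

**Step count**

Total step count: 22.
Longest linear sequence: 14 steps (steps 1–5, 10, 11, 12, 14, 15, 19, 20, 21, 22), which is 0.64 of the total. The sulfolene branch (steps 6–9), the boronate (step 13) and the aryl branch (steps 16–18) run in parallel.

**Steps most likely to fail**

Step 14 (new cobalt [4+2]) may fail in enantiocontrol at C7, in regiochemistry, or through alkyne oligomerisation. The fallback sets out from diene 19 and boronate 22 and comes back at 23. The two are combined under the established achiral protocol for alkynyl boronates (CoBr2(dppe) 10 mol%, Zn, ZnI2, CH2Cl2, rt; if zinc iodide attacks the epoxide it is replaced by Na[B(3,5-(CF3)2C6H3)4]). Without ligand control this gives 23 together with the C7 epimer of 23 F1 in about equal amounts. Because C10, C11 and C14 are already fixed the two are diastereomers, so they are separated by preparative HPLC and 23 re-enters at step 15. Stereocontrol by catalyst is thus replaced by separation.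

Step 19 (Suzuki coupling) may fail because the tetrasubstituted, doubly flanked alkenyl boronate transmetalates slowly and protodeboronation can win. The fallback sets out from 24 and 28 and comes back at 29 with the polarity reversed. Compound 24 is converted by iododeboronation (NaI, TsNClNa, THF/H2O, 0 °C) into the alkenyl iodide F2. Compound 28 is converted by zinc insertion (Zn dust, LiCl, THF, 0 °C; the aryl bromide is untouched) into the benzylic zinc bromide F3. A Negishi coupling (Pd(PPh3)4, THF, rt, 2.5 eq of the zinc reagent to cover the free hydroxyl) then joins them to give 29.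

Step 20 (carbonylative macrolactonisation) may fail because a hindered secondary allylic alcohol must capture the acylpalladium in a 15-membered ring, and the product is an allylic ester exposed to zerovalent palladium. The fallback sets out from 29 and comes back at 30 in two stages. Hydroxycarbonylation (Pd(OAc)2, Xantphos, CO 1 atm, H2O 10 eq, Et3N, dioxane, 80 °C) gives the seco acid F4, kept as its triethylammonium salt so the epoxide sees no free acid. Shiina macrolactonisation (2-methyl-6-nitrobenzoic anhydride, DMAP, Et3N, PhMe, rt, high dilution) then closes the ring by acyl activation without palladium and gives 30.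

**Further compounds**

F1 | step 14 | C7 epimer of 23 | C=C(C)[C@@H](O[Si](C)(C)C(C)(C)C)CC[C@]1(C)O[C@H]1CC[C@@H]2C(C)=CCC(C)=C2B3OC(C)(C)C(C)(C)O3
F2 | step 19 | (3S)-5-[(2S,3S)-3-{2-[(1S)-2-iodo-3,6-dimethylcyclohexa-2,5-dien-1-yl]ethyl}-2-methyloxiran-2-yl]-2-methylpent-1-en-3-ol | C=C(C)[C@@H](O)CC[C@]1(C)O[C@H]1CC[C@H]2C(C)=CCC(C)=C2I
F3 | step 19 | {[5-bromo-2-(triisopropylsilyloxy)phenyl]methyl}zinc bromide | Br[Zn]Cc1cc(Br)ccc1O[Si](C(C)C)(C(C)C)C(C)C
F4 | step 20 | seco acid, 3-{[(6S)-6-(2-{(2S,3S)-3-[(3S)-3-hydroxy-4-methylpent-4-en-1-yl]-3-methyloxiran-2-yl}ethyl)-2,5-dimethylcyclohexa-1,4-dien-1-yl]methyl}-4-(triisopropylsilyloxy)benzoic acid | C=C(C)[C@@H](O)CC[C@]1(C)O[C@H]1CC[C@H]2C(C)=CCC(C)=C2Cc3cc(ccc3O[Si](C(C)C)(C(C)C)C(C)C)C(=O)O
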